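**Easy step.** Start with the plainest thing the earlier runs show: in a closed flask, substrate meets coupling partner, which dissolves from a solid reagent, and gives the target. In the summer run, at 20 °C, the target stops climbing within hours.

| setting | winter | summer | dawn | Wednesday's | Saturday's | Sunday's |
|---|---|---|---|---|---|---|
| substrate | 0.085 M | 0.34 M | 0.17 M | 0.17 M | 0.17 M | 0.17 M |
| solid reagent | 0.187 M | 0.187 M | 0.37 M | 0.187 M | 0.187 M | 0.187 M |
| temperature | −5 °C | 20 °C | −5 °C | 0 °C | 20 °C | 40 °C |
| remark | run made earlier | run made earlier | run made earlier |  |  |  |
| time |  |  |  | 20 h | 20 h | 20 h |

| run | time / h | target / % |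
|---|---|---|
| winter | 2.00 | 0.6 |
| winter | 4.00 | 2.1 |
| winter | 6.00 | 3.5 |
| winter | 12.0 | 9.7 |
| winter | 25.0 | 21.4 |
| summer | 0.667 | 0 |
| summer | 1.33 | 1.1 |
| summer | 2.00 | 1.4 |
| summer | 4.00 | 2.0 |
| summer | 10.0 | 0.9 |
| dawn | 2.00 | 0.6 |
| dawn | 4.00 | 1.1 |
| dawn | 6.00 | 3.2 |
| dawn | 12.0 | 9.3 |
| dawn | 25.0 | 18.6 |

(each reading ± 0.5 percentage points)

- in percentages every species weighs as the substrate in it: one self-condensation product counts as two
- as a solid, counted per litre of solution: solid reagent
- the analysis behind the earlier runs scatters by 0.5 percentage points, standard deviation
- reactions considered so far: substrate -> intermediate A; coupling partner + intermediate A -> intermediate B; substrate + coupling partner -> target; coupling partner + intermediate B -> intermediate C; intermediate C -> side product; solid reagent <-> coupling partner; 2 substrate -> self-condensation product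
- at the start none of the solid reagent is in solution

* which of the two there is more of at the end, Wednesday's (target / side product)
* which of the two there is more of at the end, Saturday's (target / side product)
* which of the two there is more of at the end, Sunday's (target / side product)
* amount of target at the end, in percent of the substrate charged, Wednesday's
* amount of target at the end, in percent of the substrate charged, Saturday's
* amount of target at the end, in percent of the substrate charged, Sunday's

**Stall value.** The summer readings at 2.00 h, 4.00 h and 10.0 h are 1.4%, 2.0% and 0.9%, and with a scatter of 0.5 percentage points I see no climb in them. I assume the substrate has left by another road by then, and that target already made stays. The mean of those readings is 1.43%. I call it the stall value, the percent of charged substrate that has become target when a warm flask stops making it, a plateau yield.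

**My bracket.** Saturday's is the summer flask at half the substrate. The cold runs suggest a smaller charge does not lower the percent: winter, at 0.085 M, read 21.4% at its last point, more than dawn's 18.6% at 0.17 M, though dawn also held more solid reagent. So my floor for Saturday's is the stall value. My ceiling is a judgement, not a proof: the highest summer reading plus one scatter, 2.50%. The summer stall lies far below winter's last reading, though those two runs differ in charge as well as temperature, so it is only my guess that Sunday's, warmer still, ends under the stall value. Wednesday's is a cold flask, and the stall value says nothing about it.

**The forecast.** It gives 17%, 3% and 1% of target for Wednesday's, Saturday's and Sunday's, with target ahead on Wednesday's and side product ahead on the other two. Its ground is that “substrate loss is fast and has a much higher activation energy than coupling”. Its Saturday's figure stands above my ceiling, so there we differ, and its Sunday's figure stands under the stall value, where I put Sunday's too.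

**The flask.** On Wednesday's, Saturday's and Sunday's in turn, target ends at 15.8%, 2.04% and 0.142%, against side product at 0.219%, 21.4% and 36.2%. The forecast's choices stand and its amounts fall within the margin. Saturday's lands inside my bracket, above the floor and below the ceiling.

    substrate → intermediate A (k = 0.0720 h⁻¹, Ea = 90.0 kJ mol⁻¹)
    coupling partner + intermediate A → intermediate B (k = 0.440 L mol⁻¹ h⁻¹, Ea = 64.0 kJ mol⁻¹)
    substrate + coupling partner → target (k = 0.820 L mol⁻¹ h⁻¹, Ea = 66.0 kJ mol⁻¹)
    coupling partner + intermediate B → intermediate C (k = 2.30 L mol⁻¹ h⁻¹, Ea = 71.0 kJ mol⁻¹)
    intermediate C → side product (k = 0.0130 h⁻¹, Ea = 103 kJ mol⁻¹)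
    solid reagent ⇌ coupling partner, rate k6*(cs6 - [coupling partner]) while solid is left; crystals form when [coupling partner] > cs6 (solubility = 0.0560 M, k = 0.130 h⁻¹)
    2 substrate → self-condensation product (k = 0.00270 L mol⁻¹ h⁻¹, Ea = 65.0 kJ mol⁻¹)
    (constants at 0 °C)

**Later reading.** Saturday's shows the stop itself: substrate stands at 0% after 10.0 h, and target reads 2.04% then and 2.04% after 20.0 h. Reckon the same way on Sunday's read at 30 h. Substrate is at 0% after 20.0 h, so target should hold at 0.142%, under the stall value. That reading gives target 0.142%, and side product, at 51.8%, has passed intermediate A at 41.7%.

(The earlier runs and the new flask were generated by integration from invented constants; noise was put on by code.)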